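**Retrosynthetic overview**

1. Hypophaol (10) ⇐ C2–C3 bond. The 3,4-dimethoxybenzyl group of boronic ester 6 is joined to C2 of carbamate 4 by a sparteine-mediated lithiation–borylation (1,2-metallate rearrangement), and the C2–B bond is oxidised to C2–OH in the same flask.
2. Enabling feature: C2 is the secondary carbinol carbon of the propane chain, between the CH2 on the 2,4,6-trimethoxyphenyl ring (C1) and the CH2 on the 3,4-dimethoxyphenyl ring (C3). As an O-carbamate its oxygen directs removal of one enantiotopic C2–H, then leaves during the 1,2-shift, and is returned by C–B oxidation, so the two nearly identical arylmethyl arms never have to be told apart.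
3. Carbamate 4 ⇐ 2-(2,4,6-trimethoxyphenyl)ethanol 3 ⇐ 1,3,5-trimethoxybenzene 1 (ring lithiation, ethylene oxide).
4. Boronic ester 6 ⇐ 3,4-dimethoxybenzyl chloride 5 (Miyaura borylation).
5. No ring is formed; both benzene rings are bought intact.

Key step: step 4

Remark: the stereocentre is read as (S) (O > CH2–C6H2(OMe)3 > CH2–C6H3(OMe)2 > H); (−)-sparteine, ethylene oxide (THF solution) and 3,4-dimethoxybenzyl chloride are taken as commercial.

**Route**

Step 1
Reactants: 1 1,3,5-trimethoxybenzene
Product: 3 2-(2,4,6-trimethoxyphenyl)ethan-1-ol, via 2,4,6-trimethoxyphenyllithium 2 (not isolated)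
Conditions: n-BuLi (1.05 equiv), THF, 0 °C → rt; ethylene oxide (2 equiv, THF solution), −78 °C → rt; H2O
Reagents that add atoms: ethylene oxide, C1CO1
Why: Ortho-lithiation between two methoxy groups (all three ring C–H are equivalent) gives 2, which should open the unhindered epoxide by SN2 attack (aryllithium epoxide opening); no stereocentre is formed.

Step 2
Reactants: 3 2-(2,4,6-trimethoxyphenyl)ethan-1-ol
Product: 4 2-(2,4,6-trimethoxyphenyl)ethyl N,N-diisopropylcarbamate
Conditions: i-Pr2NC(O)Cl (1.2 equiv), Et3N (1.5 equiv), CH2Cl2, reflux
Reagents that add atoms: N,N-diisopropylcarbamoyl chloride, CC(C)N(C(C)C)C(=O)Cl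
Why: O-carbamoylation of a primary alcohol (nucleophilic acyl substitution) installs the hindered carbamate that later directs the lithiation and serves as leaving group; no stereocentre is formed.

Step 3
Reactants: 5 3,4-dimethoxybenzyl chloride
Product: 6 2-(3,4-dimethoxybenzyl)-4,4,5,5-tetramethyl-1,3,2-dioxaborolane
Conditions: B2pin2 (1.1 equiv), Pd(dba)2 (3 mol%), P(4-MeOC6H4)3 (6 mol%), KOAc (1.5 equiv), toluene, 50 °C
Reagents that add atoms: bis(pinacolato)diboron, CC1(C)OB(OC1(C)C)B1OC(C)(C)C(C)(C)O1
Why: Miyaura borylation of a benzylic chloride (oxidative addition of C–Cl to Pd(0), transmetalation with the acetate-activated diboron, reductive elimination) should give the benzylic pinacol boronate; no stereocentre is formed.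

Step 4
Reactants: 4 2-(2,4,6-trimethoxyphenyl)ethyl N,N-diisopropylcarbamate; 6 2-(3,4-dimethoxybenzyl)-4,4,5,5-tetramethyl-1,3,2-dioxaborolane
Product: 10 hypophaol ((S)-1-(3,4-dimethoxyphenyl)-3-(2,4,6-trimethoxyphenyl)propan-2-ol), via lithiated carbamate 7 (not isolated), via boronate complex 8 (not isolated), via secondary boronic ester 9 (not isolated)
Conditions: s-BuLi (1.1 equiv), (−)-sparteine (1.2 equiv), Et2O, −78 °C, 5 h; 6 (1.3 equiv), −78 °C, 1 h; MgBr2·OEt2, −78 °C → reflux, 16 h; then 2 M NaOH, 30% H2O2, THF, 0 °C → rt
Reagents that add atoms: hydrogen peroxide, OO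
Why: s-BuLi/(−)-sparteine, bound to the carbamate C=O, removes the pro-S hydrogen of the O–CH2 group (C2) to give the configurationally stable (S)-organolithium 7; boronic ester 6 captures it at boron with retention to give ate complex 8; on warming with MgBr2 the 3,4-dimethoxybenzyl group migrates from boron to C2 antiperiplanar to the departing carbamate (1,2-metallate rearrangement with inversion), which forms the C2–C3 bond and gives (S)-9; alkaline peroxide then converts C–B into C–OH with retention. The closest known reaction type is the one-pot lithiation–borylation–oxidation of primary alkyl N,N-diisopropylcarbamates with pinacol boronic esters, a reagent-controlled Matteson-type homologation. No ring is closed. The only stereocentre (C2) is set by the chiral diamine in the deprotonation and passed on by three stereospecific events (retention at borylation, inversion at migration, retention at oxidation), which together should lead to the (S)-alcohol. The step needs site selectivity for the O–CH2 hydrogens over the two ring hydrogens that each lie between two methoxy groups and over the benzylic CH2, and enantiotopic selectivity between the two C2 hydrogens; the carbamate carbonyl should secure the first by holding the base next to C2 (complex-induced proximity), helped by the small excess of s-BuLi in ether at −78 °C, and sparteine secures the second. Because the stereo-determining event distinguishes two hydrogens and not the two arylmethyl arms, the pseudo-symmetry of the 1,3-diarylpropan-2-ol, which would defeat an asymmetric ketone reduction, is of no concern.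

**Compound list**

1 | 1,3,5-trimethoxybenzene | COc1cc(OC)cc(OC)c1 | starting material
2 | 2,4,6-trimethoxyphenyllithium | [Li]c1c(OC)cc(OC)cc1OC | intermediate (not isolated)
3 | 2-(2,4,6-trimethoxyphenyl)ethan-1-ol | COc1cc(OC)c(CCO)c(OC)c1 | intermediate
4 | 2-(2,4,6-trimethoxyphenyl)ethyl N,N-diisopropylcarbamate | COc1cc(OC)c(CCOC(=O)N(C(C)C)C(C)C)c(OC)c1 | intermediate
5 | 3,4-dimethoxybenzyl chloride (4-(chloromethyl)-1,2-dimethoxybenzene) | COc1ccc(CCl)cc1OC | starting material
6 | 2-(3,4-dimethoxybenzyl)-4,4,5,5-tetramethyl-1,3,2-dioxaborolane | COc1ccc(CB2OC(C)(C)C(C)(C)O2)cc1OC | intermediate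
7 | (S)-1-lithio-2-(2,4,6-trimethoxyphenyl)ethyl N,N-diisopropylcarbamate (sparteine complex, diamine not drawn) | COc1cc(OC)c(C[C@@H](OC(=O)N(C(C)C)C(C)C)[Li])c(OC)c1 | intermediate (not isolated)
8 | lithium (S)-[1-(diisopropylcarbamoyloxy)-2-(2,4,6-trimethoxyphenyl)ethyl](3,4-dimethoxybenzyl)(pinacolato)borate | COc1cc(OC)c(C[C@@H](OC(=O)N(C(C)C)C(C)C)[B-]3(Cc2ccc(OC)c(OC)c2)OC(C)(C)C(C)(C)O3)c(OC)c1.[Li+] | intermediate (not isolated)
9 | (S)-2-[1-(3,4-dimethoxyphenyl)-3-(2,4,6-trimethoxyphenyl)propan-2-yl]-4,4,5,5-tetramethyl-1,3,2-dioxaborolane | COc1cc(OC)c(C[C@@H](B3OC(C)(C)C(C)(C)O3)Cc2ccc(OC)c(OC)c2)c(OC)c1 | intermediate (not isolated)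
10 | hypophaol, (S)-1-(3,4-dimethoxyphenyl)-3-(2,4,6-trimethoxyphenyl)propan-2-ol | COc1cc(OC)c(C[C@@H](O)Cc2ccc(OC)c(OC)c2)c(OC)c1 | target

**Step count**

Total: 4 steps. Longest linear sequence: 3 steps (steps 1, 2, 4).

**Steps most likely to fail**

Step 4. What may go wrong: s-BuLi may deprotonate the electron-rich ring (the hydrogens flanked by two methoxy groups) or the benzylic CH2 in competition with the O–CH2 group. This would consume base and lower conversion, and the 1,2-migration of the ate complex may also stay incomplete. The fallback uses chiral-pool chemistry, sets out from 1 (lithiated to 2 as in step 1) and comes back to the route at 10. Commercial 3,4-dimethoxyphenylmagnesium bromide is added to (S)-epichlorohydrin (ClC[C@@H]1CO1) with catalytic CuI in THF at −40 °C; attack at the epoxide CH2 should give (S)-1-chloro-3-(3,4-dimethoxyphenyl)propan-2-ol F1. Aqueous NaOH in THF should close it to (S)-2-(3,4-dimethoxybenzyl)oxirane F2 without touching the stereocentre. Aryllithium 2 then opens F2 at its terminal carbon with BF3·OEt2 in THF at −78 °C, which should give 10 directly. The stereocentre is bought with the epichlorohydrin and is never a reacting centre.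

Step 1. What may go wrong: the doubly ortho-substituted aryllithium may open ethylene oxide slowly, so that oligomerisation of the epoxide and protonation back to 1 compete. The fallback sets out from 1 and comes back at 3. Vilsmeier–Haack formylation (POCl3, DMF) should give 2,4,6-trimethoxybenzaldehyde F3. Wittig methylenation (Ph3PCH3Br, KOt-Bu, THF) should give 2,4,6-trimethoxystyrene F4. Anti-Markovnikov hydroboration–oxidation (9-BBN, THF; NaOH, H2O2) should then give 3.

Step 3. What may go wrong: homocoupling of the electron-rich benzylic chloride on palladium to the bibenzyl, and protodeboronation of the benzylic boronate during purification. The fallback sets out from 5 and comes back at 6. Under Barbier conditions (Mg turnings, pinacolborane, THF, rt), 3,4-dimethoxybenzylmagnesium chloride F5 is formed and trapped at once at boron with hydride as leaving group, which keeps its concentration low and should suppress Wurtz coupling.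

**Further compounds**

F1 | step 4 | (S)-1-chloro-3-(3,4-dimethoxyphenyl)propan-2-ol | COc1ccc(C[C@H](O)CCl)cc1OC
F2 | step 4 | (S)-2-(3,4-dimethoxybenzyl)oxirane | COc1ccc(C[C@H]2CO2)cc1OC
F3 | step 1 | 2,4,6-trimethoxybenzaldehyde | COc1cc(OC)c(C=O)c(OC)c1
F4 | step 1 | 2,4,6-trimethoxystyrene (2-ethenyl-1,3,5-trimethoxybenzene) | COc1cc(OC)c(C=C)c(OC)c1
F5 | step 3 | 3,4-dimethoxybenzylmagnesium chloride | COc1ccc(C[Mg]Cl)cc1OC
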